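The meeting opened on a comparison: the spring run reached half of its charge as mono adduct in 15.4 min, while the dusk run, charged with more substrate, took longer, 24.0 min, both figures being readings.

in all of them: gas 11 mM (held)

| run | substrate | remark | time |
|---|---|---|---|
| spring | 0.087 M | run made earlier |  |
| dusk | 0.20 M | run made earlier |  |
| Monday's | 0.13 M |  | 40 min |
| Friday's | 0.13 M |  | 60 min |

| spring: time / min | spring: mono adduct / % | dusk: time / min | dusk: mono adduct / % |
|---|---|---|---|
| 5.00 | 15.3 | 5.00 | 11.1 |
| 10.0 | 33.6 | 10.0 | 22.8 |
| 15.0 | 48.9 | 15.0 | 32.9 |
| 20.0 | 61.6 | 20.0 | 41.0 |
| 25.0 | 71.2 | 25.0 | 52.3 |
| 30.0 | 78.0 | 30.0 | 59.2 |

(readings scatter by 1 percentage point)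

1. which of the two there is more of at the end, Monday's (double product / mono adduct)
2. which of the two there is more of at the end, Friday's (double product / mono adduct)
3. final mono adduct, as a percentage of the substrate charged, in Monday's
4. final mono adduct, as a percentage of the substrate charged, in Friday's

- at the start none of the gas is in solution

The process chemist proposed to carry a single quantity. She drew a straight line through the two readings against the charge of substrate, and read 18.7 min at 0.13 M as the half-time of the charge, the time by which half of the substrate charged has reacted. She warned that two charges give a line and no test of it, and that the figure reads reacted substrate as mono adduct.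

The kineticist objected that the readings of the spring run do not keep the equal half-times of a pseudo-first-order loss: its next halving took 12.4 min, shorter than the first. He therefore scaled the next half-time of Monday's and Friday's charge by that reading, to 15.0 min, and held it there.

The chair noted that the spring run still rose 6.8 percentage points in its last interval, so the meeting expected mono adduct to stay ahead of double product. My own reckoning from these half-times puts reacted substrate at 81.4% in Monday's and 92.6% in Friday's.

The forecast names mono adduct for Monday's and mono adduct for Friday's, with 78% (71% to 83%) and 87% (74% to 93%) of mono adduct, below my figures for reacted substrate, and says “Mono adduct should dominate in both runs”.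

The flask gives 81.4% mono adduct against 3.90% double product in Monday's, and 86.4% against 7.27% in Friday's.

    gas ⇌ coupling partner, rate k1*(csat - [coupling partner]) (kL = 0.580 /min)
    coupling partner + double product → tris adduct + by-product (k = 2.60 /M/min)
    substrate + coupling partner → mono adduct + by-product (k = 9.00 /M/min)
    coupling partner + mono adduct → double product + by-product (k = 0.400 /M/min)

In Monday's flask the half-life of mono adduct by its reaction with the coupling partner, 3.7 h at 40.0 min, is long against the run's 40 min and against the half-time of 18.7 min, while the half-life of substrate by its own reaction with the coupling partner stands at 9.8 min. The same line, carried on from 18.7 min, gives a half-time of 48.2 min for the neighbour charged with 0.52 M, longer than that flask's 40 min, and that neighbour ends with 58.5% of its substrate still there.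

(All runs come from a simulation for an exercise.)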